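**Retrosynthetic overview**

1. Betaethrin E (25) comes from triol 23 by acylation of the ring A benzylic alcohol with palmitoyl chloride; 23 comes from the key-step product 21 by hydrogenolysis of the benzyl ether and desilylation.
2. The route rests on ring B, whose six carbons carry the diaryl ether oxygen at C1, the methyl at C3, the hydroxyl at C5 and the ester at C6. Cutting C3–C4 and C6–C1 leaves C4–C5–C6 with its ester (methyl acetoacetate, used as bis-silyl dienol ether 18) and C1(OAr)–C2–C3(CH3) (aryloxy-ynone 14).
3. Ynone 14 comes from ring A phenol 8 through dichlorovinyl ether 10 (trichloroethylene) and acylation of the derived lithium aryloxyacetylide, so the crowded ether oxygen is bonded to an sp carbon and never has to be joined to a preformed arene.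
4. Phenol 8 comes from 2-hydroxy-4-methoxybenzaldehyde (1) by benzylation, Baeyer–Villiger oxidation, ortho-formylation, reduction and silylation.
5. Ring order: ring A is bought; ring B is the only ring made, in step 10.

Key step: step 10

Remark: the target has no stereocentre; the transient intermediates 19 and 20 are racemic and their stereocentres vanish on aromatisation, and silyl enol ether 16 is used as an E/Z mixture because its geometry is erased in step 9.

**Route**

Step 1
Reactants: 1 2-hydroxy-4-methoxybenzaldehyde
Product: 2 2-(benzyloxy)-4-methoxybenzaldehyde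
Conditions: BnBr (1.1 equiv), K2CO3, DMF, rt
Reagents that add atoms: benzyl bromide, BrCc1ccccc1
Why: Williamson ether synthesis, in which the phenoxide of the salicylaldehyde is the only nucleophile and the benzylic bromide a reactive electrophile.

Step 2
Reactants: 2 2-(benzyloxy)-4-methoxybenzaldehyde
Product: 4 2-(benzyloxy)-4-methoxyphenol, via aryl formate 3 (not isolated)
Conditions: mCPBA, CH2Cl2, rt; then K2CO3 (cat.), MeOH, rt
Reagents that add atoms: 3-chloroperoxybenzoic acid (mCPBA), OOC(=O)c1cccc(Cl)c1
Why: Baeyer–Villiger oxidation, in which the aryl group carrying ortho and para alkoxy donors migrates in preference to hydride, followed by mild methanolysis of the formate.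

Step 3
Reactants: 4 2-(benzyloxy)-4-methoxyphenol; 5 paraformaldehyde
Product: 6 3-(benzyloxy)-2-hydroxy-5-methoxybenzaldehyde
Conditions: 5 (3 equiv), MgCl2, Et3N, MeCN, reflux; 1 M HCl work-up
Reagents that add atoms: none
Why: Magnesium-mediated ortho-formylation of a phenol, in which the magnesium phenoxide directs formaldehyde to the only free ortho position and excess formaldehyde serves as the hydride acceptor.

Step 4
Reactants: 6 3-(benzyloxy)-2-hydroxy-5-methoxybenzaldehyde
Product: 7 2-(benzyloxy)-6-(hydroxymethyl)-4-methoxyphenol
Conditions: NaBH4, MeOH, 0 °C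
Reagents that add atoms: none
Why: Hydride reduction of the aldehyde by NaBH4, with no other reducible group present.

Step 5
Reactants: 7 2-(benzyloxy)-6-(hydroxymethyl)-4-methoxyphenol
Product: 8 2-(benzyloxy)-4-methoxy-6-[(triisopropylsilyloxy)methyl]phenol
Conditions: TIPSCl (1.05 equiv), imidazole, CH2Cl2, 0 °C to rt
Reagents that add atoms: triisopropylsilyl chloride, CC(C)[Si](Cl)(C(C)C)C(C)C
Why: Chemoselective silylation, in which the bulky silyl chloride should react with the primary benzylic alcohol much faster than with the 2,6-disubstituted phenol.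

Step 6
Reactants: 8 2-(benzyloxy)-4-methoxy-6-[(triisopropylsilyloxy)methyl]phenol; 9 trichloroethylene
Product: 10 1-(benzyloxy)-2-[(E)-1,2-dichloroethenyloxy]-5-methoxy-3-[(triisopropylsilyloxy)methyl]benzene
Conditions: 9 (2 equiv), K2CO3, DMF, 70 °C
Reagents that add atoms: none
Why: Elimination–addition, in which base turns trichloroethylene into dichloroacetylene and the phenoxide adds to it in anti fashion to give the (E)-dichlorovinyl ether, a known way to make aryl dichlorovinyl ethers.

Step 7
Reactants: 10 the (E)-dichlorovinyl ether; 11 N-methoxy-N-methylacetamide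
Product: 14 4-{2-(benzyloxy)-4-methoxy-6-[(triisopropylsilyloxy)methyl]phenoxy}but-3-yn-2-one, via chloroalkynyl ether 12 (not isolated), via lithium aryloxyacetylide 13 (not isolated)
Conditions: n-BuLi (2.2 equiv), THF, –78 to –40 °C; then 11 (1.5 equiv), –78 to –20 °C; inverse quench into cold dilute HCl/Et2O
Reagents that add atoms: none
Why: Dehydrochlorination and chlorine–lithium exchange by n-BuLi give the lithium aryloxyacetylide, and its acylation by the Weinreb amide stops at the chelated tetrahedral adduct and releases the ynone only on work-up (Weinreb ketone synthesis).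

Step 8
Reactants: 15 methyl acetoacetate
Product: 16 methyl 3-(trimethylsilyloxy)but-2-enoate (E/Z mixture)
Conditions: TMSCl, Et3N, hexane, rt
Reagents that add atoms: chlorotrimethylsilane, C[Si](C)(C)Cl
Why: O-silylation of the enol of a beta-keto ester with TMSCl and an amine base (silyl enol ether formation).

Step 9
Reactants: 16 methyl 3-(trimethylsilyloxy)but-2-enoate
Product: 18 (Z)-1-methoxy-1,3-bis(trimethylsilyloxy)buta-1,3-diene, via lithium dienolate 17 (not isolated)
Conditions: LiN(iPr)2, THF, –78 °C; then TMSCl, –78 °C to rt; used without chromatography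
Reagents that add atoms: chlorotrimethylsilane, C[Si](C)(C)Cl
Why: Kinetic gamma-deprotonation of the vinylogous ester by the lithium amide gives the extended dienolate, which is silylated on oxygen to the bis(silyloxy)diene.

Step 10
Reactants: 14 the aryloxy-ynone; 18 (Z)-1-methoxy-1,3-bis(trimethylsilyloxy)buta-1,3-diene
Product: 21 methyl 2-{2-(benzyloxy)-4-methoxy-6-[(triisopropylsilyloxy)methyl]phenoxy}-6-hydroxy-4-methylbenzoate, via aldol adduct 19 (not isolated), via hydroxycyclohexenone 20 (not isolated)
Conditions: 18 (1.5 equiv), TiCl4 (1.1 equiv), CH2Cl2, 4 Å molecular sieves, –78 to 0 °C; aq NaHCO3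
Reagents that add atoms: none
Why: Proposed new method: TiCl4 bound to the ketone oxygen of 14 should steer the terminal carbon of diene 18 into a Mukaiyama aldol addition at the carbonyl carbon (C3–C4 bond), because attack at the aryloxy-bearing sp carbon would give only an allenolate and is screened by the 2,6-disubstituted ring A, so the tertiary propargylic titanium alkoxide 19 results. Acid activation of the ynol ether at its carbon remote from oxygen then lets the central carbon of the beta-keto ester add to the aryloxy-bearing carbon (C6–C1 bond) in a 6-endo-dig closure to 20, and loss of the tertiary hydroxyl as water with enolisation of the former acetoacetate ketone aromatises ring B. The closest known reaction type is the TiCl4-mediated formal [3+3] cyclocondensation of 1,3-bis(silyloxy)buta-1,3-dienes with 3-silyloxy- or 3-alkoxy-enones and related 1,3-dielectrophiles to give salicylates; an aryloxy-ynone as the dielectrophile is the untested extension. No stereocentre is created in the product. The step needs 1,2- rather than 1,4-addition in the first bond formation (otherwise the 4-aryloxy-6-methyl isomer forms) and carbon–carbon closure before any Meyer–Schuster-type transfer of oxygen to the ynol ether carbon, which low temperature, strict exclusion of water and the steric shielding by ring A are meant to secure.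

Step 11
Reactants: 21 the benzyl- and silyl-protected diaryl ether
Product: 22 methyl 2-hydroxy-6-{2-hydroxy-4-methoxy-6-[(triisopropylsilyloxy)methyl]phenoxy}-4-methylbenzoate
Conditions: H2 (1 atm), Pd/C (10% Pd on carbon), EtOAc, rt
Reagents that add atoms: none
Why: Palladium-catalysed hydrogenolysis cleaves the aryl benzyl ether, while the silyl-protected benzylic C–O bond of ring A, the methyl ester and the diaryl ether should stay intact under neutral conditions.

Step 12
Reactants: 22 the silyl ether
Product: 23 methyl 2-hydroxy-6-[2-hydroxy-6-(hydroxymethyl)-4-methoxyphenoxy]-4-methylbenzoate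
Conditions: Bu4NF, AcOH, THF, 0 °C to rt
Reagents that add atoms: none
Why: Fluoride-induced desilylation driven by Si–F bond formation, buffered with acetic acid so that the phenols and the methyl ester are not exposed to basic fluoride.

Step 13
Reactants: 23 the triol; 24 palmitoyl chloride
Product: 25 betaethrin E, methyl 2-hydroxy-6-{2-hydroxy-4-methoxy-6-[(palmitoyloxy)methyl]phenoxy}-4-methylbenzoate
Conditions: 24 (1.05 equiv), 2,4,6-collidine, CH2Cl2, –40 to 0 °C
Reagents that add atoms: none
Why: Chemoselective O-acylation with an acid chloride and a weak, non-nucleophilic base, in which the neutral primary benzylic alcohol should react faster than the two phenols, one held in a hydrogen bond to the ester carbonyl of ring B and the other flanked by the diaryl ether oxygen.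

**Compound list**

1 | 2-hydroxy-4-methoxybenzaldehyde | COc1ccc(C=O)c(O)c1 | starting material
2 | 2-(benzyloxy)-4-methoxybenzaldehyde | COc1ccc(C=O)c(OCc2ccccc2)c1 | intermediate
3 | 2-(benzyloxy)-4-methoxyphenyl formate (not isolated) | COc1ccc(OC=O)c(OCc2ccccc2)c1 | intermediate
4 | 2-(benzyloxy)-4-methoxyphenol | COc1ccc(O)c(OCc2ccccc2)c1 | intermediate
5 | paraformaldehyde (source of formaldehyde) | C=O | starting material
6 | 3-(benzyloxy)-2-hydroxy-5-methoxybenzaldehyde | COc1cc(C=O)c(O)c(OCc2ccccc2)c1 | intermediate
7 | 2-(benzyloxy)-6-(hydroxymethyl)-4-methoxyphenol | COc1cc(CO)c(O)c(OCc2ccccc2)c1 | intermediate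
8 | 2-(benzyloxy)-4-methoxy-6-[(triisopropylsilyloxy)methyl]phenol | COc1cc(CO[Si](C(C)C)(C(C)C)C(C)C)c(O)c(OCc2ccccc2)c1 | intermediate
9 | trichloroethylene | ClC=C(Cl)Cl | starting material
10 | 1-(benzyloxy)-2-[(E)-1,2-dichloroethenyloxy]-5-methoxy-3-[(triisopropylsilyloxy)methyl]benzene | Cl/C=C(/Cl)Oc1c(CO[Si](C(C)C)(C(C)C)C(C)C)cc(OC)cc1OCc1ccccc1 | intermediate
11 | N-methoxy-N-methylacetamide | CC(=O)N(C)OC | starting material
12 | 1-(benzyloxy)-2-[(chloroethynyl)oxy]-5-methoxy-3-[(triisopropylsilyloxy)methyl]benzene (not isolated) | ClC#COc1c(CO[Si](C(C)C)(C(C)C)C(C)C)cc(OC)cc1OCc1ccccc1 | intermediate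
13 | lithium {2-(benzyloxy)-4-methoxy-6-[(triisopropylsilyloxy)methyl]phenoxy}acetylide (not isolated) | [Li]C#COc1c(CO[Si](C(C)C)(C(C)C)C(C)C)cc(OC)cc1OCc1ccccc1 | intermediate
14 | 4-{2-(benzyloxy)-4-methoxy-6-[(triisopropylsilyloxy)methyl]phenoxy}but-3-yn-2-one | CC(=O)C#COc1c(CO[Si](C(C)C)(C(C)C)C(C)C)cc(OC)cc1OCc1ccccc1 | intermediate
15 | methyl acetoacetate | COC(=O)CC(C)=O | starting material
16 | methyl 3-(trimethylsilyloxy)but-2-enoate (E/Z mixture) | COC(=O)C=C(C)O[Si](C)(C)C | intermediate
17 | lithium 1-methoxy-3-(trimethylsilyloxy)buta-1,3-dien-1-olate (OLi cis to C3; not isolated) | CO/C(O[Li])=C/C(=C)O[Si](C)(C)C | intermediate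
18 | (Z)-1-methoxy-1,3-bis(trimethylsilyloxy)buta-1,3-diene | CO/C(O[Si](C)(C)C)=C/C(=C)O[Si](C)(C)C | intermediate
19 | methyl 7-{2-(benzyloxy)-4-methoxy-6-[(triisopropylsilyloxy)methyl]phenoxy}-5-hydroxy-5-methyl-3-oxohept-6-ynoate (racemic, present as its titanium alkoxide; not isolated) | COC(=O)CC(=O)CC(C)(O)C#COc1c(CO[Si](C(C)C)(C(C)C)C(C)C)cc(OC)cc1OCc1ccccc1 | intermediate
20 | methyl 6-{2-(benzyloxy)-4-methoxy-6-[(triisopropylsilyloxy)methyl]phenoxy}-4-hydroxy-4-methyl-2-oxocyclohex-5-ene-1-carboxylate (racemic mixture of diastereomers; not isolated) | COC(=O)C1C(=O)CC(C)(O)C=C1Oc1c(CO[Si](C(C)C)(C(C)C)C(C)C)cc(OC)cc1OCc1ccccc1 | intermediate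
21 | methyl 2-{2-(benzyloxy)-4-methoxy-6-[(triisopropylsilyloxy)methyl]phenoxy}-6-hydroxy-4-methylbenzoate | COC(=O)c1c(O)cc(C)cc1Oc1c(CO[Si](C(C)C)(C(C)C)C(C)C)cc(OC)cc1OCc1ccccc1 | intermediate
22 | methyl 2-hydroxy-6-{2-hydroxy-4-methoxy-6-[(triisopropylsilyloxy)methyl]phenoxy}-4-methylbenzoate | COC(=O)c1c(O)cc(C)cc1Oc1c(CO[Si](C(C)C)(C(C)C)C(C)C)cc(OC)cc1O | intermediate
23 | methyl 2-hydroxy-6-[2-hydroxy-6-(hydroxymethyl)-4-methoxyphenoxy]-4-methylbenzoate | COC(=O)c1c(O)cc(C)cc1Oc1c(CO)cc(OC)cc1O | intermediate
24 | palmitoyl chloride | CCCCCCCCCCCCCCCC(Cl)=O | starting material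
25 | betaethrin E | CCCCCCCCCCCCCCCC(=O)OCc1cc(OC)cc(O)c1Oc1cc(C)cc(O)c1C(=O)OC | target

**Step count**

Total: 13 steps. Longest linear sequence: 11 steps (steps 1–7, then 10–13); the diene branch (steps 8 and 9) joins at step 10.

**Steps most likely to fail**

Step 10 (proposed new method). Three things may go wrong. The first bond formation may take the conjugate course at the aryloxy-bearing alkyne carbon and give the wrong regiochemistry. The propargylic titanium alkoxide may rearrange in Meyer–Schuster fashion to an aryl enoate, after which Dieckmann-type closure expels the ring A phenoxide. The activated ynol ether may be captured by the neighbouring benzyl or silyl ether oxygen. The fallback uses known chemistry, sets out from phenol 8 and joins a preformed ring B instead of building it. Commercial methyl 2,6-dihydroxy-4-methylbenzoate (COC(=O)c1c(O)cc(C)cc1O) is monobenzylated (BnBr, K2CO3, acetone) to methyl 2-(benzyloxy)-6-hydroxy-4-methylbenzoate F1. This is converted (Tf2O, pyridine, CH2Cl2) into methyl 2-(benzyloxy)-4-methyl-6-(trifluoromethylsulfonyloxy)benzoate F2. Palladium-catalysed C–O cross-coupling of F2 with 8 (Pd(OAc)2, the ligand tBuXPhos, K3PO4, toluene, 100 °C; Buchwald–Hartwig-type diaryl ether synthesis) should give methyl 2-(benzyloxy)-6-{2-(benzyloxy)-4-methoxy-6-[(triisopropylsilyloxy)methyl]phenoxy}-4-methylbenzoate F3. Hydrogenolysis of both benzyl ethers (H2, Pd/C, EtOAc) brings the material back to the route at compound 22.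

Step 7. The liberated N,O-dimethylhydroxylamine or water may add across the electron-poor ynol ether during work-up, or acylation of the acetylide may be incomplete. The fallback sets out from dichlorovinyl ether 10 and replaces the one-pot acylation by addition and oxidation. The acetylide 13 generated as before is trapped with acetaldehyde at –78 °C to give racemic 4-{2-(benzyloxy)-4-methoxy-6-[(triisopropylsilyloxy)methyl]phenoxy}but-3-yn-2-ol F4, so no amine is released. Oxidation of the propargylic alcohol with activated MnO2 in CH2Cl2 then returns to the route at ynone 14.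

Step 13. The ring A phenol may be acylated in competition with the benzylic alcohol, or more than one hydroxyl may be acylated. The fallback sets out from triol 23 and reverses the roles of the partners. In a Mitsunobu esterification with palmitic acid (PPh3, diisopropyl azodicarboxylate, THF, 0 °C) the primary alcohol is made the electrophile and the carboxylate, the most acidic pronucleophile present, is the only species alkylated, so the phenols cannot be acylated. It arrives directly at target 25.

**Further compounds**

F1 | step 10 | methyl 2-(benzyloxy)-6-hydroxy-4-methylbenzoate | COC(=O)c1c(O)cc(C)cc1OCc1ccccc1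
F2 | step 10 | methyl 2-(benzyloxy)-4-methyl-6-(trifluoromethylsulfonyloxy)benzoate | COC(=O)c1c(OS(=O)(=O)C(F)(F)F)cc(C)cc1OCc1ccccc1
F3 | step 10 | methyl 2-(benzyloxy)-6-{2-(benzyloxy)-4-methoxy-6-[(triisopropylsilyloxy)methyl]phenoxy}-4-methylbenzoate | COC(=O)c1c(OCc2ccccc2)cc(C)cc1Oc1c(CO[Si](C(C)C)(C(C)C)C(C)C)cc(OC)cc1OCc1ccccc1
F4 | step 7 | 4-{2-(benzyloxy)-4-methoxy-6-[(triisopropylsilyloxy)methyl]phenoxy}but-3-yn-2-ol (racemic) | CC(O)C#COc1c(CO[Si](C(C)C)(C(C)C)C(C)C)cc(OC)cc1OCc1ccccc1
F0 | step 13 | none | none
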